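Remark on the chemistry: ring A is numbered C1 (carbon bearing OH), C2 (carbon bearing the ether oxygen), then C3 (Br), C4 (H), C5 (Br), C6 (Br); ring B atoms carry a prime. Compounds 1 and 9 are assumed to be purchasable, and the target is achiral.

## The problem

Compound 15 is 2,3,5-tribromo-6-(2,4-dibromophenoxy)phenol: two benzene rings joined by one ether oxygen, with no stereocentre, so the whole problem is one of regiochemistry on ring A. Ring B is simply the aryl group of commercial 2,4-dibromophenol (9). Ring A carries OH at C1, the aryloxy group at C2 and bromine at C3, C5 and C6, and its only hydrogen sits at C4, para to the hydroxyl. Electrophilic bromination of a simpler 2-aryloxyphenol would go first to that para carbon and would also attack the free ortho position C6' of ring B, so the bromines cannot be put in last. The ether oxygen sits on a carbon flanked by OH and Br, a hindered site for substitution chemistry, and a copper- or palladium-catalysed coupling would have to distinguish five C–Br bonds. Those C–Br bonds are the fragile part of the molecule: they undergo halogen–metal exchange, insertion by low-valent metals and hydrogenolysis, and an aryl anion placed ortho to one of them can expel bromide; the acidic phenol is best unveiled last. The enabling feature is that C3 to C6 reproduce the Br, H, Br, Br sequence of 1,2,4,5-tetrabromobenzene (1), while C1 and C2, the only oxygen-bearing carbons, are adjacent. They are therefore the two carbons of an aryne, across which an oxygen nucleophile and a one-carbon stand-in for the hydroxyl can be added in one operation.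

## Retrosynthesis

**15 from 13.** The C1–OH bond is traced back to a C1–CHO bond: 15 would come from aldehyde 13, by way of aryl formate 14, through a Baeyer–Villiger (Dakin-type) oxidation and methanolysis. A formyl group is chosen because no electrophilic oxygen source is compatible with fluoride and phenoxide, whereas formyl is the smallest carbon electrophile an aryl anion can capture and peracid converts it to hydroxyl without touching C–Br bonds. The skeleton is not simplified, but the O/C pattern at C2/C1 of 13 is what an aryne difunctionalisation produces. The forward step asks for migration of an electron-poor aryl group in preference to hydride.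

**13 from 8 and 10.** Both the C2–O and the C1–CHO bond of 13 are cut, leaving aryne 11 and the elements of aryl formate 10; formally the aryne inserts into the O–CHO bond. Cutting C2–O alone (displacement of an ortho halogen of a benzaldehyde by phenoxide) is the conventional neighbour and is kept in reserve. The double cut is preferred because it removes both ortho substituents at once and reduces ring A to a tribrominated benzyne with no oxygen at all. That aryne is released from silyl triflate 8 by fluoride, so no organometallic reagent meets the five C–Br bonds or the formate. The forward reaction must place the phenoxide at C2 rather than C1, two carbons that differ only in remote substitution, and must deliver a formyl group rather than a proton to aryl anion 12.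

**10 from 9.** The formyl–oxygen bond is cut; 10 is the O-formyl derivative of purchasable 9, made in one step with a mixed formic anhydride. The electron-poor phenoxide is the leaving group that makes 10 a strong formyl donor.

**8 from 5 and 4.** The O–S bond and the C2–Si bond of 8 are cut, leading back through silyl ether 5 to phenol 4; forward, bromine–lithium exchange, O-to-C silyl shift and triflation follow in one flask. A phenol with two different ortho bromines would be closer to commercial material but would offer several competing exchange sites. In symmetrical 4 both ortho bromines are equivalent and are the only ones whose exchange gives a lithium flanked by oxygen and bromine. The forward reaction requires the silyl shift to outrun loss of LiBr from ortho-bromoaryllithium 6.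

**4 from 1.** The C–O bond of 4 is cut back to a C–H bond of 1. The two hydrogens of 1 are equivalent and each is acidified by two flanking bromines, so deprotonation, borylation (via 2 and 3) and oxidation install the single oxygen. This brings the Br, H, Br, Br array of ring A intact from a cheap arene.

## Roads not taken

**Alternative 1:** The cut runs through ring A itself. The C2–C3 and C1–C6 bonds are broken, giving 3,5-dibromo-2-pyrone A2 and the aryloxyalkynylboronate A3. Forward, a [4+2] cycloaddition followed by loss of CO2 would give aryl boronate A1, in which the ether oxygen and a boron standing for the hydroxyl are already adjacent. Oxidation of the C–B bond and a bromination at C6 would finish the synthesis.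
- Merits: cycloaddition and cycloreversion of 2-pyrones with alkynylboronates is a known reaction class, which the aryne insertion of the chosen plan is not. Regiochemistry would be governed by a strongly polarised ynol ether rather than by a remote bromine. In both respects this road is the better one.
- Weak points: A1 carries only two of the three ring A bromines. The C6 bromine would have to enter after oxidation, on a phenol whose para carbon C4 (which must stay unsubstituted) and whose ring B position C6' are both open. The selectivity problem therefore returns at the last step. A3 is a sensitive ynol ether and boronate in one, and its usual preparation through an aryloxyacetylide needs an alkyllithium in the presence of the ring B bromines. The cycloaddition of the pyrone with an alkyne also needs prolonged heating.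
- Comparison: the road is longer. Against the better precedent for forming A1, the chosen plan sets that all five bromines arrive in place from purchased materials, that no late halogenation is needed, and that a conventional route to its key intermediate exists.

**Alternative 2:** No skeletal bond of ring A is cut. All five C–Br bonds are taken back at once to 4-methoxy-3-phenoxyaniline A4, which has the amino group at C4 and a methyl ether at C1. Forward, five equivalents of Br2 in acetic acid would give the pentabromide A5. The amino group would then be removed by diazotisation and reduction, and the methyl ether cleaved with BBr3.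
- Merits: the reagents are the cheapest possible, no cryogenic organometallic is used, and every reaction type is classical. The amino group activates C3 and C5 and at the same time marks C4 as the future C–H. In precedent and operational simplicity this road is better than the chosen plan.
- Weak points: the step must stop at exactly three bromines on ring A and two on ring B. The third ring A bromine must enter C6, meta to nitrogen, on a ring that already carries two bromines and, as HBr accumulates, an ammonium group. Ring B meanwhile keeps a free ortho position C6' activated by the ether oxygen. Under- and over-bromination are therefore both likely, and the products would be hard to separate. A4 itself needs two or three steps.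
- Comparison: the length is similar. The chosen plan sets positional certainty against it: no bromine is introduced by electrophilic substitution on the diaryl ether.

**Alternative 3:** The cut runs through ring B. The C1'–C2' and C5'–C6' bonds are broken, leading to the ethynyl ether A6 of a ring A phenol and again to pyrone A2. Forward, cycloaddition and loss of CO2 would give A7, the methyl ether of 15, and BBr3 would free the phenol.
- Merits: the 2,4-dibromo pattern of ring B is written into the pyrone. The hindered diaryl ether bond is never made by substitution, because the oxygen is on ring A from the start. Ring A regiochemistry is settled before the key step, which in that respect is more secure than the aryne addition.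
- Weak points: the key step builds the ring that can be bought as 9. It leaves the real difficulty untouched, namely a ring A phenol with the Br, H, Br, Br array and two differentiated oxygens. Such a phenol is not available by brominating a guaiacol, since the position para to the free hydroxyl is the one that must stay unsubstituted. Terminal aryl ynol ethers are made by elimination with two equivalents of alkyllithium, which three aryl bromides would not survive, and they are thermally fragile under hot cycloaddition conditions.
- Comparison: the chosen plan spends its key step on ring A, where the complexity lies, and takes the ring A substitution from a commodity arene.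

Key step: step 5

## Route

Step 1
Reactants: 1 1,2,4,5-tetrabromobenzene
Product: 4 2,3,5,6-tetrabromophenol, via 2,3,5,6-tetrabromophenyllithium 2 (not isolated), via lithium aryltriisopropoxyborate 3 (not isolated)
Conditions: LiN(iPr)2 (1.1 equiv) added to 1 and B(OiPr)3 (1.3 equiv), THF, −78 °C; then AcOH, 30% aq. H2O2, 0 °C to rt
Reagents that add atoms: hydrogen peroxide, OO (the phenol oxygen); triisopropyl borate, CC(C)OB(OC(C)C)OC(C)C (its boron is carried only in 3 and is lost on oxidation)
Why: Lithiation–borylation–oxidation with in situ quench: one of the two equivalent C–H bonds of 1, each acidified by two flanking bromines, is deprotonated with the borate already present, so aryllithium 2 is converted at once into ate complex 3 before it can lose LiBr. Oxidative C–B to C–O cleavage under acidic conditions should then give the phenol while avoiding the base-promoted protodeboronation typical of di-ortho-halogenated arylboron compounds.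

Step 2
Reactants: 4 2,3,5,6-tetrabromophenol
Product: 5 trimethyl(2,3,5,6-tetrabromophenoxy)silane
Conditions: (Me3Si)2NH, THF, 65 °C; volatiles removed in vacuo, crude product used directly
Reagents that add atoms: hexamethyldisilazane, C[Si](C)(C)N[Si](C)(C)C
Why: O-Silylation of an acidic phenol with hexamethyldisilazane releases only ammonia, so the hydrolytically labile aryl silyl ether can be carried on after simple evaporation.

Step 3
Reactants: 5 trimethyl(2,3,5,6-tetrabromophenoxy)silane
Product: 8 3,5,6-tribromo-2-(trimethylsilyl)phenyl trifluoromethanesulfonate, via ortho-lithiated silyl ether 6 (not isolated), via lithium 2-silylphenoxide 7 (not isolated)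
Conditions: n-BuLi (1.05 equiv), THF, −100 to −78 °C; then Tf2O, −100 °C to rt
Reagents that add atoms: trifluoromethanesulfonic anhydride, O=S(=O)(OS(=O)(=O)C(F)(F)F)C(F)(F)F
Why: Bromine–lithium exchange should take place at one of the two equivalent bromines ortho to oxygen, the only site that gives a lithium flanked by O and Br; aryllithium 6 then undergoes the anionic 1,3 O-to-C silyl shift (retro-Brook rearrangement) to phenoxide 7, which Tf2O traps on oxygen. This is the standard one-flask route to 2-silylaryl triflates.

Step 4
Reactants: 9 2,4-dibromophenol
Product: 10 2,4-dibromophenyl formate
Conditions: HCO2H and Ac2O premixed (60 °C, then cooled); 9, NaOAc, toluene, 0 °C to rt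
Reagents that add atoms: formic acid, O=CO
Why: O-Formylation of a phenol with acetic formic anhydride generated from formic acid and acetic anhydride; the formyl carbonyl is the more electrophilic end of the mixed anhydride, so the formate rather than the acetate should form.

Step 5
Reactants: 8 3,5,6-tribromo-2-(trimethylsilyl)phenyl trifluoromethanesulfonate; 10 2,4-dibromophenyl formate
Product: 13 2,3,5-tribromo-6-(2,4-dibromophenoxy)benzaldehyde, via 3,4,6-tribromobenzyne 11 (not isolated), via aryl anion 12 (not isolated)
Conditions: KF (3 equiv), 18-crown-6 (3 equiv), 10 (2.5 equiv), THF, −20 to 0 °C, slow addition of 8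
Reagents that add atoms: none
Why: Proposed new method: fluoride attacks the silicon of 8 and triflate leaves, giving aryne 11 without any persistent organometallic. 2,4-Dibromophenoxide, first set free from 10 by fluoride, adds to the aryne carbon that bore silicon (C2), and the resulting aryl anion 12 at C1 takes the formyl group of a second molecule of 10. The tetrahedral adduct expels 2,4-dibromophenoxide, which carries a chain, so that in sum the aryne inserts into the O–CHO bond and forms C2–O and C1–CHO. The closest known reaction types are fluoride-triggered three-component couplings of arynes with oxygen or nitrogen nucleophiles and carbonyl electrophiles, and aryne insertions into acyl–carbon, acyl–nitrogen and carboxylic acid C–O bonds. No ring is closed and no stereocentre is formed. The first selectivity needed is regiochemical: both aryne carbons have an ortho bromine, so the bias rests on the C5 bromine, which stabilises negative charge at C1 (meta) better than at C2 (para), and on the buttressed C6 bromine, which shields C1 from the nucleophile; both effects direct oxygen to C2. The second is formylation rather than protonation of 12, which aprotic THF, an excess of the strongly formyl-donating electron-poor formate, and slow generation of the aryne at low temperature are meant to secure.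

Step 6
Reactants: 13 2,3,5-tribromo-6-(2,4-dibromophenoxy)benzaldehyde
Product: 15 2,3,5-tribromo-6-(2,4-dibromophenoxy)phenol, via aryl formate 14 (not isolated)
Conditions: mCPBA, CH2Cl2, 0 to 40 °C; then MeOH, HCl (cat.), rt
Reagents that add atoms: 3-chloroperoxybenzoic acid (mCPBA), OOC(=O)c1cccc(Cl)c1
Why: Baeyer–Villiger (Dakin-type) oxidation: the peracid adds to the aldehyde and ring A migrates to oxygen in the Criegee adduct, helped by the ortho aryloxy oxygen, to give formate 14, which methanol cleaves to the phenol. The C–Br bonds and the diaryl ether are inert to peracid.

## Compound list

1 | 1,2,4,5-tetrabromobenzene | Brc1cc(Br)c(Br)cc1Br | starting material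
2 | 2,3,5,6-tetrabromophenyllithium (formed in situ) | [Li]c1c(Br)c(Br)cc(Br)c1Br | intermediate
3 | lithium triisopropoxy(2,3,5,6-tetrabromophenyl)borate (formed in situ) | [Li+].CC(C)O[B-](OC(C)C)(OC(C)C)c1c(Br)c(Br)cc(Br)c1Br | intermediate
4 | 2,3,5,6-tetrabromophenol | Oc1c(Br)c(Br)cc(Br)c1Br | intermediate
5 | trimethyl(2,3,5,6-tetrabromophenoxy)silane | C[Si](C)(C)Oc1c(Br)c(Br)cc(Br)c1Br | intermediate
6 | [3,4,6-tribromo-2-(trimethylsilyloxy)phenyl]lithium (formed in situ) | [Li]c1c(Br)cc(Br)c(Br)c1O[Si](C)(C)C | intermediate
7 | lithium 3,5,6-tribromo-2-(trimethylsilyl)phenoxide (formed in situ) | [Li+].[O-]c1c(Br)c(Br)cc(Br)c1[Si](C)(C)C | intermediate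
8 | 3,5,6-tribromo-2-(trimethylsilyl)phenyl trifluoromethanesulfonate | C[Si](C)(C)c1c(Br)cc(Br)c(Br)c1OS(=O)(=O)C(F)(F)F | intermediate
9 | 2,4-dibromophenol | Oc1ccc(Br)cc1Br | starting material
10 | 2,4-dibromophenyl formate | O=COc1ccc(Br)cc1Br | intermediate
11 | 3,4,6-tribromobenzyne (3,4,6-tribromo-1,2-didehydrobenzene, formed in situ) | BrC1=CC(Br)=C(Br)C#C1 | intermediate
12 | potassium 2,3,5-tribromo-6-(2,4-dibromophenoxy)benzen-1-ide (formed in situ) | [K+].[C-]1=C(Br)C(Br)=CC(Br)=C1Oc1ccc(Br)cc1Br | intermediate
13 | 2,3,5-tribromo-6-(2,4-dibromophenoxy)benzaldehyde | O=Cc1c(Br)c(Br)cc(Br)c1Oc1ccc(Br)cc1Br | intermediate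
14 | 2,3,5-tribromo-6-(2,4-dibromophenoxy)phenyl formate (formed in situ) | O=COc1c(Br)c(Br)cc(Br)c1Oc1ccc(Br)cc1Br | intermediate
15 | 2,3,5-tribromo-6-(2,4-dibromophenoxy)phenol | Oc1c(Br)c(Br)cc(Br)c1Oc1ccc(Br)cc1Br | target

## Step count and risks

Total step count: 6. Longest linear sequence: 5 steps (steps 1, 2, 3, 5, 6); step 4 is a one-step side branch.

**Step 5 (key step, Proposed new method).** Four processes could defeat it.
- Protonation of aryl anion 12 in place of formyl transfer: fluoride and the chain-carrying phenoxide can also decarbonylate the formate to CO and a phenol, which is a proton source.
- Poor regioselectivity of phenoxide addition: both aryne carbons carry an ortho bromine, and only a remote bromine and a buttressing effect tell them apart.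
- Expulsion of bromide from C6 of 12, which would open a second aryne.
- Addition of 12 to aldehyde already formed.

The fallback uses known chemistry only and sets out from 1, with 9 as the nucleophile. Lithiation of 1 with LiN(iPr)2 in THF at −78 °C and quench with DMF would give 2,3,5,6-tetrabromobenzaldehyde F1. Nucleophilic aromatic substitution with 9 (K2CO3, DMF, 60 to 80 °C) would displace one of the two equivalent ortho bromines activated by the formyl group and rejoin the route at 13. Symmetry removes the regiochemical question. This detour is two steps and shorter than steps 1 to 5, so it is also the benchmark against which the insertion should be judged.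

**Step 6.** The likely failure is hydride rather than aryl migration in the Criegee adduct, because three bromines lower the migratory aptitude of ring A; oxidation would then stop at the carboxylic acid level. The fallback sets out from 13. Addition of MeMgBr (THF, −78 °C) would give racemic 1-[2,3,5-tribromo-6-(2,4-dibromophenoxy)phenyl]ethanol F2. Dess–Martin oxidation would give 1-[2,3,5-tribromo-6-(2,4-dibromophenoxy)phenyl]ethanone F3. Baeyer–Villiger oxidation of this methyl ketone with CF3CO3H, in which methyl cannot compete with aryl, would give 2,3,5-tribromo-6-(2,4-dibromophenoxy)phenyl acetate F4. Methanolysis (K2CO3, MeOH) would rejoin the route at 15.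

**Step 3.** Loss of LiBr from ortho-bromoaryllithium 6 could precede the silyl shift, exchange could occur at a bromine meta to oxygen, and triflation of the hindered phenoxide 7 could be incomplete. The fallback sets out from 4. Protection with MOMCl and iPr2NEt would give 1,2,4,5-tetrabromo-3-(methoxymethoxy)benzene F5. Addition of n-BuLi to F5 and Me3SiCl in THF at −100 °C (chelation-directed exchange with in situ external silylation in place of the intramolecular shift) would give [3,4,6-tribromo-2-(methoxymethoxy)phenyl]trimethylsilane F6. HCl in MeOH would give 3,5,6-tribromo-2-(trimethylsilyl)phenol F7. Tf2O and pyridine in CH2Cl2 would rejoin the route at 8.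

**Step 1.** Aryllithium 2 could eliminate LiBr before it is borylated, and the di-ortho-brominated arylboron intermediate could be protodeboronated during oxidation, returning 1. The fallback sets out from 1 and uses no organometallic. Mononitration (HNO3, H2SO4) would give 1,2,4,5-tetrabromo-3-nitrobenzene F8. Reduction with Fe in AcOH would give 2,3,5,6-tetrabromoaniline F9. Diazotisation with NaNO2 in H2SO4 would give 2,3,5,6-tetrabromobenzenediazonium hydrogen sulfate F10, and hydrolysis in hot aqueous H2SO4 would rejoin the route at 4.

## Further compounds

F1 | step 5 | 2,3,5,6-tetrabromobenzaldehyde | O=Cc1c(Br)c(Br)cc(Br)c1Br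
F2 | step 6 | 1-[2,3,5-tribromo-6-(2,4-dibromophenoxy)phenyl]ethanol (racemic) | CC(O)c1c(Br)c(Br)cc(Br)c1Oc1ccc(Br)cc1Br
F3 | step 6 | 1-[2,3,5-tribromo-6-(2,4-dibromophenoxy)phenyl]ethanone | CC(=O)c1c(Br)c(Br)cc(Br)c1Oc1ccc(Br)cc1Br
F4 | step 6 | 2,3,5-tribromo-6-(2,4-dibromophenoxy)phenyl acetate | CC(=O)Oc1c(Br)c(Br)cc(Br)c1Oc1ccc(Br)cc1Br
F5 | step 3 | 1,2,4,5-tetrabromo-3-(methoxymethoxy)benzene | COCOc1c(Br)c(Br)cc(Br)c1Br
F6 | step 3 | [3,4,6-tribromo-2-(methoxymethoxy)phenyl]trimethylsilane | COCOc1c(Br)c(Br)cc(Br)c1[Si](C)(C)C
F7 | step 3 | 3,5,6-tribromo-2-(trimethylsilyl)phenol | Oc1c(Br)c(Br)cc(Br)c1[Si](C)(C)C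
F8 | step 1 | 1,2,4,5-tetrabromo-3-nitrobenzene | O=[N+]([O-])c1c(Br)c(Br)cc(Br)c1Br
F9 | step 1 | 2,3,5,6-tetrabromoaniline | Nc1c(Br)c(Br)cc(Br)c1Br
F10 | step 1 | 2,3,5,6-tetrabromobenzenediazonium hydrogen sulfate | N#[N+]c1c(Br)c(Br)cc(Br)c1Br.OS(=O)(=O)[O-]
A1 | alternative 1 | 2-[3,5-dibromo-2-(2,4-dibromophenoxy)phenyl]-4,4,5,5-tetramethyl-1,3,2-dioxaborolane | CC1(C)OB(OC1(C)C)c1cc(Br)cc(Br)c1Oc1ccc(Br)cc1Br
A2 | alternative 1 | 3,5-dibromo-2H-pyran-2-one (3,5-dibromo-2-pyrone) | O=C1OC=C(Br)C=C1Br
A3 | alternative 1 | 2-[(2,4-dibromophenoxy)ethynyl]-4,4,5,5-tetramethyl-1,3,2-dioxaborolane | CC1(C)OB(C#COc2ccc(Br)cc2Br)OC1(C)C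
A4 | alternative 2 | 4-methoxy-3-phenoxyaniline | COc1ccc(N)cc1Oc1ccccc1
A5 | alternative 2 | 2,3,6-tribromo-5-(2,4-dibromophenoxy)-4-methoxyaniline | COc1c(Br)c(Br)c(N)c(Br)c1Oc1ccc(Br)cc1Br
A6 | alternative 3 | 1,2,5-tribromo-4-(ethynyloxy)-3-methoxybenzene | COc1c(Br)c(Br)cc(Br)c1OC#C
A7 | alternative 3 | 1,2,5-tribromo-4-(2,4-dibromophenoxy)-3-methoxybenzene | COc1c(Br)c(Br)cc(Br)c1Oc1ccc(Br)cc1Br
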